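A direct plan would build ring B last: (S)-3,7-dimethyloct-1-yn-3-ol A1 and the ring A-bearing 3-hydroxy-2-pyrone A2 would be tied through a diisopropylsilyl ketal, an intramolecular pyrone–alkyne Diels–Alder reaction with loss of CO2 would give the arene, and desilylation and debenzylation would finish.
Its weakest stretches would be these:
(a) The run-up to the benzylic chloride A3 from creosol (formylation, demethylation, double benzylation, reduction, chlorination) would spend five steps on protecting-group and redox changes before the single C–C bond formed in the Negishi coupling with A4.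
(b) The chiral alkynol A1 would need four steps from geraniol (asymmetric epoxidation, hydrogenation, chlorination, base-induced fragmentation), a long detour for one stereocentre on an eight-carbon piece.
(c) The bromopyrone A4 would depend on borylation–oxidation at only one of the two C–Br bonds of dibromopyrone A5, and the mixed silaketal (symmetrical ketals compete) followed by a 160 °C cycloaddition at high dilution would put all three fragments at risk in one late thermal step.

Retrosynthetic overview
1. Feature used: in ring B the carbinol carbon (C2 of the 6-methylheptan-2-yl group, bearing OH, CH3 and the 4-methylpentyl chain) sits para to the CH2 bridge and ortho to the phenol carbon; without that phenol oxygen, ring B is a para-phenylene whose two C–H bonds next to the carbinol are equivalent.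
2. Key disconnection: the bond between the carbinol carbon and the first chain CH2 is made together with the stereocentre by lithiation–borylation of the (R)-benzylic carbamate 8 with the alkyl boronic ester 10 (stereospecific 1,2-metalate rearrangement), followed by C–B oxidation.
3. The ring B phenol C–O bond is made afterwards by carbinol-directed C–H silylation and Tamao–Fleming oxidation; the diarylmethane bond (ring A carbon to CH2) comes from ortho-lithiation of ketal 2 and Negishi coupling with the commercial bromide 3.
4. No ring of the core is built: both benzene rings are bought, and only two five-membered auxiliary rings are closed and opened again (the catechol ketal first, the oxasilole late).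
5. Avoided by design: no benzylic halide of ring A and no benzyl ethers (the catechol C–H bond is used directly under one ketal), no chiral alkynol from a terpene degradation (the stereocentre comes from a catalytic ketone reduction and a stereospecific rearrangement), no pyrone and no hot cycloaddition.

Key step: step 6

Remark: compounds 1, 3 and 9 and all reagents are taken as commercial; ring A is the methylcatechol ring and ring B the phenol ring.

Step 1
Reactants: 1 4-methylbenzene-1,2-diol (4-methylcatechol)
Product: 2 5-methyl-2,2-diphenyl-1,3-benzodioxole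
Conditions: Ph2CCl2 (1.2 equiv), neat, 170 °C
Reagents that add atoms: dichlorodiphenylmethane, ClC(Cl)(c1ccccc1)c1ccccc1
Why: Ketal formation from a catechol and a geminal dichloride; the diphenylmethylene ketal masks both phenols in one step, has no acidic hydrogen, directs ortho-lithiation through its ring oxygen atoms and leaves at the end under neutral hydrogenolysis.

Step 2
Reactants: 2 5-methyl-2,2-diphenyl-1,3-benzodioxole; 3 1-[4-(bromomethyl)phenyl]ethan-1-one
Product: 6 1-{4-[(6-methyl-2,2-diphenyl-1,3-benzodioxol-4-yl)methyl]phenyl}ethan-1-one, via aryllithium 4 (not isolated), via arylzinc chloride 5 (not isolated)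
Conditions: 2, n-BuLi (1.1 equiv), TMEDA (1.1 equiv), THF, −78 → 0 °C; ZnCl2 (1.2 equiv), 0 °C; then 3 (0.9 equiv), Pd(PPh3)4 (3 mol%), THF, 23 → 50 °C
Reagents that add atoms: n-butyllithium, [Li]CCCC (lithium of 4 only); zinc chloride, Cl[Zn]Cl (zinc and chlorine of 5 only)
Why: Directed ortho-metalation followed by Negishi cross-coupling of an arylzinc chloride with a benzylic bromide: the ring oxygen directs lithiation to C7 of 2, the only ortho position not flanked by the methyl group, and the arylzinc reagent couples at the benzylic C–Br bond without adding to the ketone.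

Step 3
Reactants: 6 1-{4-[(6-methyl-2,2-diphenyl-1,3-benzodioxol-4-yl)methyl]phenyl}ethan-1-one
Product: 7 (1R)-1-{4-[(6-methyl-2,2-diphenyl-1,3-benzodioxol-4-yl)methyl]phenyl}ethan-1-ol
Conditions: RuCl[(R,R)-TsDPEN](p-cymene) (1 mol%), HCO2H–Et3N (5:2), 30 °C
Reagents that add atoms: none
Why: Noyori asymmetric transfer hydrogenation of an aryl methyl ketone; the (R,R)-configured ruthenium hydride is expected to deliver hydride to the face that gives the (R)-1-arylethanol, as with simple para-substituted acetophenones.

Step 4
Reactants: 7 (1R)-1-{4-[(6-methyl-2,2-diphenyl-1,3-benzodioxol-4-yl)methyl]phenyl}ethan-1-ol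
Product: 8 (1R)-1-{4-[(6-methyl-2,2-diphenyl-1,3-benzodioxol-4-yl)methyl]phenyl}ethyl di(propan-2-yl)carbamate
Conditions: iPr2NCOCl (1.5 equiv), Et3N (2 equiv), CH2Cl2, reflux
Reagents that add atoms: di(propan-2-yl)carbamoyl chloride, CC(C)N(C(C)C)C(Cl)=O
Why: O-Carbamoylation of a secondary alcohol; no bond to the stereocentre is broken, so the (R) configuration is kept, and the hindered carbamate is the group that later directs and stabilises the benzylic lithiation.

Step 5
Reactants: 9 4-methylpent-1-ene
Product: 10 4,4,5,5-tetramethyl-2-(4-methylpentyl)-1,3,2-dioxaborolane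
Conditions: pinacolborane (1.1 equiv), [Ir(cod)Cl]2 (1.5 mol%), dppm (3 mol%), CH2Cl2, 23 °C
Reagents that add atoms: pinacolborane, [H]B1OC(C)(C)C(C)(C)O1
Why: Iridium-catalysed anti-Markovnikov hydroboration of a terminal alkene, which puts boron on the terminal carbon and gives the primary alkyl boronic ester.

Step 6
Reactants: 8 (1R)-1-{4-[(6-methyl-2,2-diphenyl-1,3-benzodioxol-4-yl)methyl]phenyl}ethyl di(propan-2-yl)carbamate; 10 4,4,5,5-tetramethyl-2-(4-methylpentyl)-1,3,2-dioxaborolane
Product: 14 (2S)-6-methyl-2-{4-[(6-methyl-2,2-diphenyl-1,3-benzodioxol-4-yl)methyl]phenyl}heptan-2-ol, via lithiated carbamate 11 (not isolated), via boronate complex 12 (not isolated), via tertiary boronic ester 13 (not isolated)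
Conditions: 8, s-BuLi (1.3 equiv), Et2O, −78 °C; 10 (1.5 equiv), −78 °C, then → 23 °C; then 2 M NaOH, 30% H2O2, THF, 0 → 23 °C
Reagents that add atoms: hydrogen peroxide, OO (oxygen of the hydroxyl group); sec-butyllithium, CCC(C)[Li] (lithium of 11 and 12 only)
Why: Lithiation–borylation: s-BuLi removes the benzylic hydrogen next to the carbamate with retention to give the configurationally stable lithium compound 11, the boronic ester 10 traps it with retention as boronate 12, on warming the 4-methylpentyl group shifts from boron to carbon anti to the leaving carbamate (1,2-metalate rearrangement, inversion) to give the tertiary boronic ester 13, and alkaline peroxide oxidises the C–B bond with retention. The closest known reaction type is the conversion of secondary benzylic di(propan-2-yl)carbamates and primary alkyl pinacol boronic esters into tertiary benzylic alcohols. The step closes no ring; it forms the bond between the carbinol carbon and the first CH2 of the side chain and so joins the C16 diarylmethane to the C6 chain. The one new stereocentre is controlled by the (R) centre of 8: the sequence retention, retention, inversion, retention amounts to replacing the carbinol hydrogen of the (R)-alcohol by the alkyl group with retention, which is the (S) configuration of the target (the descriptor changes because the chain outranks methyl). The step needs deprotonation next to the carbamate and not at the diarylmethane CH2, which precomplexation of the base by the carbamate carbonyl at −78 °C in ether should secure, and it needs full stereospecificity, which the absence of any ortho substituent on ring B at this stage favours.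

Step 7
Reactants: 14 (2S)-6-methyl-2-{4-[(6-methyl-2,2-diphenyl-1,3-benzodioxol-4-yl)methyl]phenyl}heptan-2-ol
Product: 16 (3S)-1,1-diethyl-3-methyl-6-[(6-methyl-2,2-diphenyl-1,3-benzodioxol-4-yl)methyl]-3-(4-methylpentyl)-1,3-dihydro-2,1-benzoxasilole, via hydridosilyl ether 15 (not isolated)
Conditions: Et2SiH2 (1.5 equiv), [Ir(cod)OMe]2 (0.5 mol%), THF, 23 → 50 °C; volatiles removed; [Ir(cod)OMe]2 (1 mol%), 1,10-phenanthroline (2.5 mol%), norbornene (1.2 equiv), THF, 100 °C
Reagents that add atoms: diethylsilane, CC[SiH2]CC
Why: Hydroxyl-directed iridium-catalysed arene C–H silylation: dehydrogenative O-silylation gives the hydridosilyl ether 15, and the phenanthroline–iridium catalyst with norbornene as hydrogen acceptor closes the five-membered oxasilole at an ortho C–H bond of ring B; the two ortho positions of the para-disubstituted ring are equivalent, so only one product can form, and the stereocentre is not touched.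

Step 8
Reactants: 16 (3S)-1,1-diethyl-3-methyl-6-[(6-methyl-2,2-diphenyl-1,3-benzodioxol-4-yl)methyl]-3-(4-methylpentyl)-1,3-dihydro-2,1-benzoxasilole
Product: 17 5-[(6-methyl-2,2-diphenyl-1,3-benzodioxol-4-yl)methyl]-2-[(2S)-2-hydroxy-6-methylheptan-2-yl]phenol
Conditions: 30% H2O2 (10 equiv), KHCO3 (3 equiv), THF–MeOH (1:1), 23 °C
Reagents that add atoms: hydrogen peroxide, OO (oxygen of the phenol)
Why: Tamao–Fleming oxidation of the aryl–silicon bond of a cyclic alkoxysilane: the aryl group migrates from silicon to peroxide oxygen at the same ring carbon and hydrolysis frees the phenol and the tertiary alcohol under weakly basic conditions that do not ionise the benzylic C–O bond.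

Step 9
Reactants: 17 5-[(6-methyl-2,2-diphenyl-1,3-benzodioxol-4-yl)methyl]-2-[(2S)-2-hydroxy-6-methylheptan-2-yl]phenol
Product: 18 asperchondol A
Conditions: H2 (1 atm), 10% Pd/C, EtOAc, 23 °C
Reagents that add atoms: none
Why: Hydrogenolysis of the two benzhydryl-type C–O bonds of the diphenylmethylene ketal; under neutral, acid-free conditions the tertiary benzylic alcohol should not be reduced and the stereocentre is unaffected.

Compound list
1 | 4-methylbenzene-1,2-diol (4-methylcatechol) | Cc1ccc(O)c(O)c1 | starting material
2 | 5-methyl-2,2-diphenyl-1,3-benzodioxole | Cc1ccc2OC(c3ccccc3)(c3ccccc3)Oc2c1 | intermediate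
3 | 1-[4-(bromomethyl)phenyl]ethan-1-one | CC(=O)c1ccc(CBr)cc1 | starting material
4 | (6-methyl-2,2-diphenyl-1,3-benzodioxol-4-yl)lithium | [Li]c1cc(C)cc2OC(c3ccccc3)(c3ccccc3)Oc12 | intermediate
5 | chlorido(6-methyl-2,2-diphenyl-1,3-benzodioxol-4-yl)zinc | Cl[Zn]c1cc(C)cc2OC(c3ccccc3)(c3ccccc3)Oc12 | intermediate
6 | 1-{4-[(6-methyl-2,2-diphenyl-1,3-benzodioxol-4-yl)methyl]phenyl}ethan-1-one | CC(=O)c1ccc(Cc2cc(C)cc3OC(c4ccccc4)(c4ccccc4)Oc23)cc1 | intermediate
7 | (1R)-1-{4-[(6-methyl-2,2-diphenyl-1,3-benzodioxol-4-yl)methyl]phenyl}ethan-1-ol | C[C@@H](O)c1ccc(Cc2cc(C)cc3OC(c4ccccc4)(c4ccccc4)Oc23)cc1 | intermediate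
8 | (1R)-1-{4-[(6-methyl-2,2-diphenyl-1,3-benzodioxol-4-yl)methyl]phenyl}ethyl di(propan-2-yl)carbamate | C[C@@H](OC(=O)N(C(C)C)C(C)C)c1ccc(Cc2cc(C)cc3OC(c4ccccc4)(c4ccccc4)Oc23)cc1 | intermediate
9 | 4-methylpent-1-ene | C=CCC(C)C | starting material
10 | 4,4,5,5-tetramethyl-2-(4-methylpentyl)-1,3,2-dioxaborolane | CC(C)CCCB1OC(C)(C)C(C)(C)O1 | intermediate
11 | (1R)-1-lithio-1-{4-[(6-methyl-2,2-diphenyl-1,3-benzodioxol-4-yl)methyl]phenyl}ethyl di(propan-2-yl)carbamate (lithium in the place of the carbinol hydrogen of 8) | C[C@@]([Li])(OC(=O)N(C(C)C)C(C)C)c1ccc(Cc2cc(C)cc3OC(c4ccccc4)(c4ccccc4)Oc23)cc1 | intermediate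
12 | lithium [(1R)-1-{[di(propan-2-yl)carbamoyl]oxy}-1-{4-[(6-methyl-2,2-diphenyl-1,3-benzodioxol-4-yl)methyl]phenyl}ethyl](4-methylpentyl)(pinacolato)borate | [Li+].C[C@@]([B-]1(CCCC(C)C)OC(C)(C)C(C)(C)O1)(OC(=O)N(C(C)C)C(C)C)c1ccc(Cc2cc(C)cc3OC(c4ccccc4)(c4ccccc4)Oc23)cc1 | intermediate
13 | 4,4,5,5-tetramethyl-2-[(2R)-6-methyl-2-{4-[(6-methyl-2,2-diphenyl-1,3-benzodioxol-4-yl)methyl]phenyl}heptan-2-yl]-1,3,2-dioxaborolane | C[C@](B1OC(C)(C)C(C)(C)O1)(CCCC(C)C)c1ccc(Cc2cc(C)cc3OC(c4ccccc4)(c4ccccc4)Oc23)cc1 | intermediate
14 | (2S)-6-methyl-2-{4-[(6-methyl-2,2-diphenyl-1,3-benzodioxol-4-yl)methyl]phenyl}heptan-2-ol | Cc1cc2OC(c3ccccc3)(c3ccccc3)Oc2c(Cc2ccc([C@@](C)(O)CCCC(C)C)cc2)c1 | intermediate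
15 | diethyl{[(2S)-6-methyl-2-{4-[(6-methyl-2,2-diphenyl-1,3-benzodioxol-4-yl)methyl]phenyl}heptan-2-yl]oxy}silane | Cc1cc2OC(c3ccccc3)(c3ccccc3)Oc2c(Cc2ccc([C@@](C)(O[SiH](CC)CC)CCCC(C)C)cc2)c1 | intermediate
16 | (3S)-1,1-diethyl-3-methyl-6-[(6-methyl-2,2-diphenyl-1,3-benzodioxol-4-yl)methyl]-3-(4-methylpentyl)-1,3-dihydro-2,1-benzoxasilole | Cc1cc2OC(c3ccccc3)(c3ccccc3)Oc2c(Cc2ccc3c(c2)[Si](CC)(CC)O[C@@]3(C)CCCC(C)C)c1 | intermediate
17 | 5-[(6-methyl-2,2-diphenyl-1,3-benzodioxol-4-yl)methyl]-2-[(2S)-2-hydroxy-6-methylheptan-2-yl]phenol | Cc1cc2OC(c3ccccc3)(c3ccccc3)Oc2c(Cc2ccc([C@@](C)(O)CCCC(C)C)c(O)c2)c1 | intermediate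
18 | asperchondol A, 3-{3-hydroxy-4-[(2S)-2-hydroxy-6-methylheptan-2-yl]benzyl}-5-methylbenzene-1,2-diol | Cc1cc(O)c(O)c(Cc2ccc([C@@](C)(O)CCCC(C)C)c(O)c2)c1 | target

Total step count: 9. Longest linear sequence: 8 steps (steps 1 to 4 and 6 to 9, from 1); step 5 is a one-step branch.

The three steps most likely to fail:

Step 6 (lithiation–borylation). What may go wrong: deprotonation at the doubly benzylic CH2 of the diarylmethane in competition with the carbamate-directed lithiation, or loss of stereochemical fidelity if boronate formation becomes reversible before the migration. The fallback would set out from ketone 6 and come back to the route at 14 by a catalytic enantioselective alkyl addition. Bis(4-methylpentyl)zinc F1 (from 9 by hydroboration with Et2BH and boron–zinc exchange with Et2Zn) would be added to 6 in the presence of Ti(OiPr)4 and the C2-symmetric bis(hydroxycamphorsulfonamide) ligand of trans-cyclohexane-1,2-diamine, the ligand enantiomer being chosen to give the (S)-alcohol. Steps 3 and 4 would then be left out.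

Step 7 (carbinol-directed C–H silylation). What may go wrong: the ring closure at silicon may be slow at the hindered tertiary silyl ether, so that redistribution of the silane to disiloxanes takes over. The fallback would set out from 14 and come back to the route at 17 by a silyl-directed borylation that needs no ring closure. The hydridosilyl ether 15 would be treated with B2pin2, [Ir(cod)Cl]2 and 4,4′-di-tert-butyl-2,2′-bipyridine (THF, 80 °C) to give diethyl{[(2S)-6-methyl-2-{4-[(6-methyl-2,2-diphenyl-1,3-benzodioxol-4-yl)methyl]-2-(4,4,5,5-tetramethyl-1,3,2-dioxaborolan-2-yl)phenyl}heptan-2-yl]oxy}silane F2. NaBO3·4H2O in THF–water would then oxidise the C–B bond to the phenol and hydrolyse the silyl ether to give 17.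

Step 2 (ortho-metalation and Negishi coupling). What may go wrong: partial lithiation at C4 next to the methyl group, or homocoupling of the benzylic bromide in the one-pot coupling. The fallback would set out from 2 and come back to the route at 6 through an isolable boron reagent. Iridium-catalysed C–H borylation of 2 (B2pin2, [Ir(cod)OMe]2, 4,4′-di-tert-butyl-2,2′-bipyridine, THF, 80 °C), which avoids C–H bonds ortho to an alkyl group, would give 4,4,5,5-tetramethyl-2-(6-methyl-2,2-diphenyl-1,3-benzodioxol-4-yl)-1,3,2-dioxaborolane F3. Suzuki–Miyaura coupling of this boronic ester with 3 (PdCl2(dppf), K3PO4, THF–H2O, 60 °C) would give 6.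

Further compounds
F1 | step 6 | bis(4-methylpentyl)zinc | CC(C)CCC[Zn]CCCC(C)C
F2 | step 7 | diethyl{[(2S)-6-methyl-2-{4-[(6-methyl-2,2-diphenyl-1,3-benzodioxol-4-yl)methyl]-2-(4,4,5,5-tetramethyl-1,3,2-dioxaborolan-2-yl)phenyl}heptan-2-yl]oxy}silane | Cc1cc2OC(c3ccccc3)(c3ccccc3)Oc2c(Cc2ccc([C@@](C)(O[SiH](CC)CC)CCCC(C)C)c(B3OC(C)(C)C(C)(C)O3)c2)c1
F3 | step 2 | 4,4,5,5-tetramethyl-2-(6-methyl-2,2-diphenyl-1,3-benzodioxol-4-yl)-1,3,2-dioxaborolane | Cc1cc(B2OC(C)(C)C(C)(C)O2)c2OC(c3ccccc3)(c3ccccc3)Oc2c1
A1 | direct plan | (S)-3,7-dimethyloct-1-yn-3-ol | C#C[C@@](C)(O)CCCC(C)C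
A2 | direct plan | 5-[2,3-bis(benzyloxy)-5-methylbenzyl]-3-hydroxy-2H-pyran-2-one | Cc1cc(OCc2ccccc2)c(OCc2ccccc2)c(CC2=COC(=O)C(O)=C2)c1
A3 | direct plan | 1,2-bis(benzyloxy)-3-(chloromethyl)-5-methylbenzene | Cc1cc(OCc2ccccc2)c(OCc2ccccc2)c(CCl)c1
A4 | direct plan | 5-bromo-3-hydroxy-2H-pyran-2-one | O=C1OC=C(Br)C=C1O
A5 | direct plan | 3,5-dibromo-2H-pyran-2-one | O=C1OC=C(Br)C=C1Br
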